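**Retrosynthetic overview**

1. Last bonds: O–Si cleavage at C12, and C7=C8 by aldol condensation of the C8 methylene of bromo-enone 12 with (Z)-enal 15 (C1–C7). Numbering: C1 ester carbon, ring C8–C12, C9 carbonyl, C10 CBr, C11 vinylic CH, C12 carbinol, C13–C20 octenyl chain.
2. Key disconnection: the α-bromoenone C9(=O)–C10(Br)=C11 of the five-membered ring is read as a one-carbon "CBr" unit inserted into the C9=C11 enol double bond of a four-membered ring. Forward, dibromocarbene adds to silyl enol ether 10 and the resulting 5,5-dibromobicyclo[2.1.0]pentane opens under strain release, giving ring size, bromine and enone in one operation.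
3. Enabling feature: once C10 is removed, C12 lies opposite the carbonyl C9 on the mirror plane of cyclobutanone 8 (ring C8–C9–C11–C12). The only stereocentre of the target is therefore created by choosing between the enantiotopic methylenes C8 and C11 with a chiral lithium amide, and the same choice fixes on which side the CBr carbon enters.
4. Cyclobutanone 8 comes from 3-(benzyloxy)cyclobutan-1-one by propargylation, acetylide alkylation and Lindlar reduction (C13–C20, 14Z), then debenzylation and oxidation.
5. Order of rings: purchased cyclobutane → transient bicyclo[2.1.0]pentane → cyclopentenone (the only ring of the target).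

Key step: step 8

Remark: the sense of induction of the (R,R)-amide in step 7 is assumed by analogy with other prochiral cycloalkanones and is to be confirmed on the first run, the mirror-image amide being equally available; compounds 1 and 13 are taken as catalogue chemicals.

**Route**

Step 1
Reactants: 1 3-(benzyloxy)cyclobutan-1-one
Product: 2 3-(benzyloxy)-1-(prop-2-yn-1-yl)cyclobutan-1-ol (cis/trans mixture)
Conditions: propargyl bromide, Zn dust, THF, 0 °C to rt; aq NH4Cl
Reagents that add atoms: propargyl bromide, C#CCBr
Why: Barbier-type propargylation in which the allenylzinc bromide formed in situ attacks the strained cyclobutanone carbonyl through an SE2' transition state to give the homopropargylic tertiary alcohol (the future C12), the cis/trans relationship to the benzyloxy group being irrelevant because that ring carbon becomes the carbonyl C9 in step 6.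

Step 2
Reactants: 2 3-(benzyloxy)-1-(prop-2-yn-1-yl)cyclobutan-1-ol
Product: 3 {[3-(benzyloxy)-1-(prop-2-yn-1-yl)cyclobutyl]oxy}(triethyl)silane
Conditions: TESOTf, 2,6-lutidine, CH2Cl2, −78 to 0 °C
Reagents that add atoms: triethylsilyl triflate, CC[Si](CC)(CC)OS(=O)(=O)C(F)(F)F
Why: Silylation of a tertiary alcohol with a silyl triflate and a hindered pyridine base gives a triethylsilyl ether that later blocks retro-aldol opening of the 3-oxycyclobutanone, tolerates amide and alkoxide bases and is removable with fluoride at the end.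

Step 3
Reactants: 3 {[3-(benzyloxy)-1-(prop-2-yn-1-yl)cyclobutyl]oxy}(triethyl)silane
Product: 5 {[3-(benzyloxy)-1-(oct-2-yn-1-yl)cyclobutyl]oxy}(triethyl)silane, via lithium acetylide 4 (not isolated)
Conditions: n-BuLi, THF, −78 °C; then 1-iodopentane, DMPU, −78 °C to rt
Reagents that add atoms: 1-iodopentane, CCCCCI
Why: Deprotonation of the terminal alkyne and SN2 alkylation of the lithium acetylide with a primary iodide in the presence of a dipolar cosolvent completes the C13–C20 chain as the oct-2-ynyl group.

Step 4
Reactants: 5 {[3-(benzyloxy)-1-(oct-2-yn-1-yl)cyclobutyl]oxy}(triethyl)silane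
Product: 6 {[3-(benzyloxy)-1-[(2Z)-oct-2-en-1-yl]cyclobutyl]oxy}(triethyl)silane
Conditions: H2 (1 atm), Pd/CaCO3 poisoned with Pb(OAc)2, quinoline, EtOAc, rt
Reagents that add atoms: none
Why: Lindlar semihydrogenation delivers H2 syn to the alkyne and should stop at the (Z)-C14=C15 alkene, leaving the benzyl ether and the silyl ether untouched.

Step 5
Reactants: 6 {[3-(benzyloxy)-1-[(2Z)-oct-2-en-1-yl]cyclobutyl]oxy}(triethyl)silane
Product: 7 3-[(2Z)-oct-2-en-1-yl]-3-[(triethylsilyl)oxy]cyclobutan-1-ol
Conditions: lithium 4,4'-di-tert-butylbiphenylide, THF, −78 °C; then H2O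
Reagents that add atoms: none
Why: Reductive cleavage of the benzylic C–O bond by an arene radical anion (dissolving-metal type debenzylation) should free the secondary cyclobutanol while the isolated (Z)-alkene and the silyl ether, which are not reduced at −78 °C, survive.

Step 6
Reactants: 7 3-[(2Z)-oct-2-en-1-yl]-3-[(triethylsilyl)oxy]cyclobutan-1-ol
Product: 8 3-[(2Z)-oct-2-en-1-yl]-3-[(triethylsilyl)oxy]cyclobutan-1-one
Conditions: (n-Pr)4N[RuO4] (cat.), N-methylmorpholine N-oxide, 4 Å MS, CH2Cl2, rt
Reagents that add atoms: none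
Why: Ley–Griffith oxidation under neutral conditions converts the secondary cyclobutanol into the ketone without touching the alkene or the silyl ether and produces an achiral cyclobutanone whose mirror plane contains C9 and C12.

Step 7
Reactants: 8 3-[(2Z)-oct-2-en-1-yl]-3-[(triethylsilyl)oxy]cyclobutan-1-one
Product: 10 triethyl({(1S)-1-[(2Z)-oct-2-en-1-yl]-3-[(trimethylsilyl)oxy]cyclobut-2-en-1-yl}oxy)silane, via lithium enolate 9 (not isolated)
Conditions: (R,R)-bis(1-phenylethyl)amine, n-BuLi, THF, −78 to 0 °C; then TMSCl and 8 (in situ quench), −100 °C; pentane, filtration through Et3N-deactivated silica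
Reagents that add atoms: chlorotrimethylsilane, C[Si](C)(C)Cl
Why: Enantiotopic-group-selective deprotonation of a prochiral ketone by a C2-symmetric chiral lithium amide with in situ silyl trapping (asymmetric enolisation) removes a proton from only one of the two mirror-related α-methylenes, which makes C12 a stereocentre (S in 10) and decides which methylene becomes the vinylic C11 and which remains as C8, the low temperature and immediate O-silylation preventing enolate equilibration and β-elimination of the silyloxy group.

Step 8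
Reactants: 10 triethyl({(1S)-1-[(2Z)-oct-2-en-1-yl]-3-[(trimethylsilyl)oxy]cyclobut-2-en-1-yl}oxy)silane
Product: 12 (4S)-2-bromo-4-[(2Z)-oct-2-en-1-yl]-4-[(triethylsilyl)oxy]cyclopent-2-en-1-one, via dibromobicyclopentane 11 (not isolated)
Conditions: CHBr3 (1.1 equiv), KOt-Bu (2.2 equiv), hexane, −30 to 0 °C; pH 7 buffer
Reagents that add atoms: bromoform, BrC(Br)Br
Why: Dibromocarbene (from CHBr3 and KOt-Bu) adds in a concerted [2+1] cheletropic fashion to the electron-rich C9=C11 enol double bond of 10 and closes the three-membered ring of 5,5-dibromobicyclo[2.1.0]pentane 11; this strained bicycle then undergoes the thermally allowed disrotatory cyclopropyl-to-allyl electrocyclic opening with loss of the endo bromide, which cleaves the central C9–C11 bond so that the four-membered ring becomes the five-membered one (no ring is closed in this second event, it is a one-carbon ring expansion driven by release of the bicyclopentane strain), and the 2-bromo-1-siloxyallyl cation loses its trimethylsilyl group to give the α-bromoenone. The closest known reaction types are the ring expansion of cyclic ketone silyl enol ethers to α-halo-enones through their dihalocarbene adducts and the cyclopropanation/ring-opening homologation of cyclobutanone silyl enol ethers to cyclopentenones. No new stereocentre survives the step: the two bridgehead centres of 11 form as a mixture (carbene from either face) and both are erased on opening, while C12 is not a reacting centre and keeps the configuration set in step 7. The step needs chemoselectivity for the enol ether over the (Z)-C14=C15 alkene, which the far higher nucleophilicity of the oxygen-substituted alkene towards the electrophilic carbene and the use of close to one equivalent of bromoform at low temperature should secure, and regioselectivity of the enone, which is fixed because the position of the enol double bond (C9=C11, not C9=C8) dictates that the inserted CBr carbon becomes C10 and the untouched methylene becomes C8. The second equivalent of KOt-Bu scavenges Me3SiBr so that no HBr reaches the tertiary silyl ether.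

Step 9
Reactants: 13 methyl 7-hydroxyhept-5-ynoate
Product: 14 methyl (5Z)-7-hydroxyhept-5-enoate
Conditions: H2 (1 atm), Pd/CaCO3 poisoned with Pb(OAc)2, quinoline, EtOAc, rt
Reagents that add atoms: none
Why: Lindlar semihydrogenation gives the (Z)-alkene (the future C5=C6) by syn delivery of H2, the ester and the allylic alcohol being inert.

Step 10
Reactants: 14 methyl (5Z)-7-hydroxyhept-5-enoate
Product: 15 methyl (5Z)-7-oxohept-5-enoate
Conditions: Dess–Martin periodinane, pyridine, CH2Cl2, 0 °C; used at once
Reagents that add atoms: none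
Why: Dess–Martin oxidation of the allylic alcohol under buffered, mild conditions should give the (Z)-enal without isomerisation to the conjugated (E)-isomer, provided the aldehyde is used immediately.

Step 11
Reactants: 12 (4S)-2-bromo-4-[(2Z)-oct-2-en-1-yl]-4-[(triethylsilyl)oxy]cyclopent-2-en-1-one; 15 methyl (5Z)-7-oxohept-5-enoate
Product: 17 methyl (5Z)-7-{(5S)-3-bromo-5-[(2Z)-oct-2-en-1-yl]-2-oxo-5-[(triethylsilyl)oxy]cyclopent-3-en-1-yl}-7-hydroxyhept-5-enoate (diastereomer mixture at C7/C8), via lithium dienolate 16 (not isolated)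
Conditions: LiN(i-Pr)2, THF, −78 °C; then 15, −78 °C; AcOH
Reagents that add atoms: none
Why: Kinetic α'-deprotonation of the cross-conjugated enone at its only enolisable position (C8, since C12 is quaternary) gives a lithium dienolate that undergoes aldol addition to the aldehyde carbonyl of 15 at −78 °C, the two new stereocentres (C7 and C8) forming as a mixture that is erased in step 12.

Step 12
Reactants: 17 methyl (5Z)-7-{(5S)-3-bromo-5-[(2Z)-oct-2-en-1-yl]-2-oxo-5-[(triethylsilyl)oxy]cyclopent-3-en-1-yl}-7-hydroxyhept-5-enoate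
Product: 19 methyl (5Z,7E)-7-{(5R)-3-bromo-5-[(2Z)-oct-2-en-1-yl]-2-oxo-5-[(triethylsilyl)oxy]cyclopent-3-en-1-ylidene}hept-5-enoate, via mesylate 18 (not isolated)
Conditions: MsCl, Et3N (excess), CH2Cl2, −20 °C to rt; chromatography with exclusion of light
Reagents that add atoms: none
Why: Mesylation of the secondary allylic alcohol (the tertiary oxygen is silylated) followed by E1cB elimination through the enolate gives the cross-conjugated alkylidene enone, the reversible enolate pathway being expected to favour the 7E geometry in which C6 lies away from the carbonyl oxygen, with any 7Z isomer removed by chromatography.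

Step 13
Reactants: 19 methyl (5Z,7E)-7-{(5R)-3-bromo-5-[(2Z)-oct-2-en-1-yl]-2-oxo-5-[(triethylsilyl)oxy]cyclopent-3-en-1-ylidene}hept-5-enoate
Product: 20 methyl (5Z,7E)-7-{(5R)-3-bromo-5-hydroxy-5-[(2Z)-oct-2-en-1-yl]-2-oxocyclopent-3-en-1-ylidene}hept-5-enoate
Conditions: HF·pyridine, pyridine, THF, 0 °C
Reagents that add atoms: none
Why: Fluoride-mediated cleavage of the tertiary triethylsilyl ether under buffered, nearly neutral conditions (desilylation driven by the Si–F bond) should release the C12 alcohol without ionising the doubly allylic carbinol or isomerising the (5Z,7E)-dienone.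

**Compound list**

1 | 3-(benzyloxy)cyclobutan-1-one | O=C1CC(OCc2ccccc2)C1 | starting material
2 | 3-(benzyloxy)-1-(prop-2-yn-1-yl)cyclobutan-1-ol (cis/trans mixture) | OC1(CC#C)CC(OCc2ccccc2)C1 | intermediate
3 | {[3-(benzyloxy)-1-(prop-2-yn-1-yl)cyclobutyl]oxy}(triethyl)silane | C#CCC1(O[Si](CC)(CC)CC)CC(OCc2ccccc2)C1 | intermediate
4 | lithium acetylide of 3 | [Li]C#CCC1(O[Si](CC)(CC)CC)CC(OCc2ccccc2)C1 | intermediate
5 | {[3-(benzyloxy)-1-(oct-2-yn-1-yl)cyclobutyl]oxy}(triethyl)silane | CCCCCC#CCC1(O[Si](CC)(CC)CC)CC(OCc2ccccc2)C1 | intermediate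
6 | {[3-(benzyloxy)-1-[(2Z)-oct-2-en-1-yl]cyclobutyl]oxy}(triethyl)silane | CCCCC/C=C\CC1(O[Si](CC)(CC)CC)CC(OCc2ccccc2)C1 | intermediate
7 | 3-[(2Z)-oct-2-en-1-yl]-3-[(triethylsilyl)oxy]cyclobutan-1-ol | CCCCC/C=C\CC1(O[Si](CC)(CC)CC)CC(O)C1 | intermediate
8 | 3-[(2Z)-oct-2-en-1-yl]-3-[(triethylsilyl)oxy]cyclobutan-1-one (achiral) | CCCCC/C=C\CC1(O[Si](CC)(CC)CC)CC(=O)C1 | intermediate
9 | lithium (3S)-3-[(2Z)-oct-2-en-1-yl]-3-[(triethylsilyl)oxy]cyclobut-1-en-1-olate | CCCCC/C=C\C[C@@]1(O[Si](CC)(CC)CC)C=C(O[Li])C1 | intermediate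
10 | triethyl({(1S)-1-[(2Z)-oct-2-en-1-yl]-3-[(trimethylsilyl)oxy]cyclobut-2-en-1-yl}oxy)silane | CCCCC/C=C\C[C@@]1(O[Si](CC)(CC)CC)C=C(O[Si](C)(C)C)C1 | intermediate
11 | (3S)-5,5-dibromo-3-[(2Z)-oct-2-en-1-yl]-3-[(triethylsilyl)oxy]-1-[(trimethylsilyl)oxy]bicyclo[2.1.0]pentane (mixture at the ring fusion) | CCCCC/C=C\C[C@@]1(O[Si](CC)(CC)CC)C2C(Br)(Br)C2(O[Si](C)(C)C)C1 | intermediate
12 | (4S)-2-bromo-4-[(2Z)-oct-2-en-1-yl]-4-[(triethylsilyl)oxy]cyclopent-2-en-1-one | CCCCC/C=C\C[C@@]1(O[Si](CC)(CC)CC)C=C(Br)C(=O)C1 | intermediate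
13 | methyl 7-hydroxyhept-5-ynoate | OCC#CCCCC(=O)OC | starting material
14 | methyl (5Z)-7-hydroxyhept-5-enoate | OC/C=C\CCCC(=O)OC | intermediate
15 | methyl (5Z)-7-oxohept-5-enoate | O=C/C=C\CCCC(=O)OC | intermediate
16 | lithium dienolate of 12 (C8=C9–OLi) | CCCCC/C=C\C[C@@]1(O[Si](CC)(CC)CC)C=C(Br)C(O[Li])=C1 | intermediate
17 | methyl (5Z)-7-{(5S)-3-bromo-5-[(2Z)-oct-2-en-1-yl]-2-oxo-5-[(triethylsilyl)oxy]cyclopent-3-en-1-yl}-7-hydroxyhept-5-enoate (mixture at C7 and C8) | CCCCC/C=C\C[C@@]1(O[Si](CC)(CC)CC)C=C(Br)C(=O)C1C(O)/C=C\CCCC(=O)OC | intermediate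
18 | methanesulfonate of 17 | CCCCC/C=C\C[C@@]1(O[Si](CC)(CC)CC)C=C(Br)C(=O)C1C(OS(C)(=O)=O)/C=C\CCCC(=O)OC | intermediate
19 | methyl (5Z,7E)-7-{(5R)-3-bromo-5-[(2Z)-oct-2-en-1-yl]-2-oxo-5-[(triethylsilyl)oxy]cyclopent-3-en-1-ylidene}hept-5-enoate | CCCCC/C=C\C[C@@]1(O[Si](CC)(CC)CC)C=C(Br)C(=O)/C1=C/C=C\CCCC(=O)OC | intermediate
20 | methyl (5Z,7E)-7-{(5R)-3-bromo-5-hydroxy-5-[(2Z)-oct-2-en-1-yl]-2-oxocyclopent-3-en-1-ylidene}hept-5-enoate | CCCCC/C=C\C[C@@]1(O)C=C(Br)C(=O)/C1=C/C=C\CCCC(=O)OC | target

**Step count and risks**

Total step count: 13. Longest linear sequence: 11 (steps 1–8 and 11–13); steps 9–10 make the side-chain aldehyde.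

Steps most likely to fail:

Step 7. The amide may discriminate poorly between the two enantiotopic α-methylenes, because the two groups on C12 (silyloxy and allylic CH2) differ little in size; the enolate may also lose silanolate before it is trapped. Fallback, from 8 back to 10: ketone 8 is converted with KN(SiMe3)2 and Ac2O (THF, −78 °C) into the racemic enol acetate 3-[(2Z)-oct-2-en-1-yl]-3-[(triethylsilyl)oxy]cyclobut-1-en-1-yl acetate F1. Lipase-catalysed alcoholysis of the enol ester (an immobilised lipase, n-BuOH, hexane) is a kinetic resolution that returns the faster-reacting enantiomer to achiral 8, which is recycled, and leaves the slower one; the lipase is chosen by screening so that the enantiomer left is the (S)-enol acetate F2. F2 with MeLi (2 equiv, THF, −78 °C) should give enolate 9 regiospecifically, and TMSCl converts it into 10.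

Step 8. The carbene may add competitively to the C14=C15 alkene, or the alkoxide may degrade the bromo-enone once it has formed. Fallback, from 10 back to 12, in which no free carbene and no strong base are used: Et2Zn/CH2I2 (CH2Cl2, 0 °C) cyclopropanates the enol ether to the siloxybicyclo[2.1.0]pentane F3. FeCl3 in DMF (0 °C) opens it oxidatively at the central bond to the ring-expanded β-chloro ketone F4, which NaOAc in MeOH dehydrochlorinates to the cyclopentenone F5. Nucleophilic epoxidation (H2O2, NaOH, MeOH, 0 °C) should touch only the electron-poor enone and give the epoxy ketone F6. LiBr/AcOH (THF) opens the epoxide at the α-carbon C10 to the bromohydrin F7, and MsCl/Et3N eliminates the β-hydroxyl to return to 12.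

Step 12. The E1cB elimination may show poor control of the C7=C8 geometry and may isomerise the 5Z alkene. Fallback, from 12 back to 19, in which the geometry is set stereospecifically: soft enolisation of 12 with chlorodicyclohexylborane and Et3N (Et2O, −78 to 0 °C) gives the dicyclohexylboron dienolate F8. Its aldol addition to 15 through a closed chair transition state should give the anti (7,8-threo) aldol F9, drawn for the C8 epimer with the side chain cis to the silyloxy group; both C8 epimers of the anti series lead to the same alkene. Stereospecific syn-dehydration with N,N'-dicyclohexylcarbodiimide and CuCl (cat.) in toluene then converts the anti aldol into the 7E alkene 19 without passing through an enolate.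

**Further compounds**

F1 | step 7 | 3-[(2Z)-oct-2-en-1-yl]-3-[(triethylsilyl)oxy]cyclobut-1-en-1-yl acetate (racemate) | CCCCC/C=C\CC1(O[Si](CC)(CC)CC)C=C(OC(C)=O)C1
F2 | step 7 | (3S)-3-[(2Z)-oct-2-en-1-yl]-3-[(triethylsilyl)oxy]cyclobut-1-en-1-yl acetate | CCCCC/C=C\C[C@@]1(O[Si](CC)(CC)CC)C=C(OC(C)=O)C1
F3 | step 8 | (3S)-3-[(2Z)-oct-2-en-1-yl]-3-[(triethylsilyl)oxy]-1-[(trimethylsilyl)oxy]bicyclo[2.1.0]pentane (mixture at the ring fusion) | CCCCC/C=C\C[C@@]1(O[Si](CC)(CC)CC)C2CC2(O[Si](C)(C)C)C1
F4 | step 8 | 3-chloro-4-[(2Z)-oct-2-en-1-yl]-4-[(triethylsilyl)oxy]cyclopentan-1-one (carbinol carbon as in 10, mixture at C–Cl) | CCCCC/C=C\C[C@@]1(O[Si](CC)(CC)CC)C(Cl)CC(=O)C1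
F5 | step 8 | (4S)-4-[(2Z)-oct-2-en-1-yl]-4-[(triethylsilyl)oxy]cyclopent-2-en-1-one | CCCCC/C=C\C[C@@]1(O[Si](CC)(CC)CC)C=CC(=O)C1
F6 | step 8 | 2,3-epoxy-4-[(2Z)-oct-2-en-1-yl]-4-[(triethylsilyl)oxy]cyclopentan-1-one (carbinol carbon as in 10, mixture at the epoxide) | CCCCC/C=C\C[C@@]1(O[Si](CC)(CC)CC)C2OC2C(=O)C1
F7 | step 8 | 2-bromo-3-hydroxy-4-[(2Z)-oct-2-en-1-yl]-4-[(triethylsilyl)oxy]cyclopentan-1-one (carbinol carbon as in 10, mixture at C2/C3) | CCCCC/C=C\C[C@@]1(O[Si](CC)(CC)CC)C(O)C(Br)C(=O)C1
F8 | step 12 | dicyclohexylboron dienolate of 12 | CCCCC/C=C\C[C@@]1(O[Si](CC)(CC)CC)C=C(Br)C(OB(C2CCCCC2)C2CCCCC2)=C1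
F9 | step 12 | anti (7,8-threo) diastereomer of aldol 17, side chain cis to the silyloxy group | CCCCC/C=C\C[C@@]1(O[Si](CC)(CC)CC)C=C(Br)C(=O)[C@@H]1[C@@H](O)/C=C\CCCC(=O)OC
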